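**Retrosynthetic overview**
1. Target ⇒ a C5‑phenyl analogue (phenyl = masked CO2H, unveiled last with RuO4) ⇒ a 16‑methylene‑15‑ketone (exo‑face hydrogenation sets C16) ⇒ bicyclo[3.2.1]octenone whose ring D is closed by C16–C13 bond formation from an acetyl cyclohexene.
2. Ring C ⇒ Diels–Alder addition of butadiene to a spiro 3‑acetyl‑5,6‑dihydropyran‑2‑one (sets C8 and C9); the lactone ⇒ intramolecular Knoevenagel condensation of a C9 aldehyde with a C20 acetoacetate.
3. Key disconnection: the quaternary spiro carbon C10 (vinyl + CH2OH beside the C1 carbonyl) ⇒ semipinacol 1,2‑vinyl shift from C1 to C10 in a 2,3‑epoxy alcohol, itself from vinyl addition to an α‑methylene ketone and hydroxyl‑directed epoxidation.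
4. Ring A ⇒ Robinson annulation of isobutyraldehyde with methyl vinyl ketone, rhodium‑catalysed enantioselective conjugate phenylation (the only external source of chirality) and Mannich methylenation.
5. Ring order: ring A → (1,2‑shift fixes C10) → lactone → ring C → ring D.

Assumption: atom labels follow ent‑kaurane numbering (C1 bears OAc, C5 bears C6O2H, C7 lactone C=O, C8/C13 bridgeheads, C10 spiro, C15 ketone, C16–C17 CHCH3, C20 OCH2); the SMILES is read as the (1S,5R,8S,9S,10S,13R,16R) isomer.

**Step 1**
Reactants: 1 isobutyraldehyde; 2 methyl vinyl ketone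
Product: 3 4,4-dimethylcyclohex-2-en-1-one
Conditions: H2SO4 (cat.), PhH, 50 °C then reflux (Dean–Stark)
Reagents that add atoms: none
Why: Acid‑catalysed Michael addition followed by intramolecular aldol condensation (Robinson annulation) is a standard one‑flask route to this enone and creates no stereocentre.

**Step 2**
Reactants: 3 4,4-dimethylcyclohex-2-en-1-one; 4 phenylzinc bromide
Product: 5 (S)-trimethyl[(4,4-dimethyl-3-phenylcyclohex-1-en-1-yl)oxy]silane
Conditions: [RhCl((R)-binap)]2 (1.5 mol %), Me3SiCl, THF, 20 °C
Reagents that add atoms: chlorotrimethylsilane, C[Si](C)(C)Cl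
Why: Rhodium/BINAP‑catalysed asymmetric conjugate arylation with an arylzinc reagent (Hayashi type) sets C5 with the facial sense that gives (R)‑3‑arylcyclohexanones from cyclohexenone (S here because CMe2 outranks CH2), and the chlorosilane traps the enolate regiospecifically as the C1–C10 silyl enol ether.

**Step 3**
Reactants: 5 (S)-trimethyl[(4,4-dimethyl-3-phenylcyclohex-1-en-1-yl)oxy]silane
Product: 8 (S)-4,4-dimethyl-2-methylidene-3-phenylcyclohexan-1-one, via Mannich base 6 (not isolated), via ammonium iodide 7 (not isolated)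
Conditions: Me2N=CH2+ I−, CH2Cl2, rt; MeI; aq. NaHCO3, rt
Reagents that add atoms: Eschenmoser's salt (N,N-dimethylmethyleneiminium iodide), C=[N+](C)C.[I-]
Why: Mukaiyama–Mannich aminomethylation of the regiodefined silyl enol ether followed by quaternisation and E1cB elimination is the standard α‑methylenation and can only occur at C10, while C5 is untouched.

**Step 4**
Reactants: 8 (S)-4,4-dimethyl-2-methylidene-3-phenylcyclohexan-1-one; 9 vinylmagnesium bromide
Product: 10 (1R,3S)-1-ethenyl-4,4-dimethyl-2-methylidene-3-phenylcyclohexan-1-ol (vinyl trans to phenyl)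
Conditions: THF, −78 °C; aq. NH4Cl
Reagents that add atoms: none
Why: Grignard 1,2‑addition takes place on the face of the C1 carbonyl opposite the phenyl group on C5 (which shields the syn face, most strongly when axial), setting C1 with vinyl trans to phenyl, the relationship later transferred to C10.

**Step 5**
Reactants: 10 (1R,3S)-1-ethenyl-4,4-dimethyl-2-methylidene-3-phenylcyclohexan-1-ol
Product: 11 4-ethenyl-7,7-dimethyl-8-phenyl-1-oxaspiro[2.5]octan-4-ol (epoxide O cis to OH; vinyl trans to phenyl)
Conditions: VO(acac)2 (2 mol %), t-BuOOH, CH2Cl2, 0 °C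
Reagents that add atoms: tert-butyl hydroperoxide, CC(C)(C)OO
Why: Vanadium‑catalysed hydroxyl‑directed epoxidation picks the more electron‑rich 1,1‑disubstituted allylic alkene over the vinyl group and delivers oxygen syn to the hydroxyl, and the epoxide configuration is consumed in the next step.

**Step 6 (key step)**
Reactants: 11 4-ethenyl-7,7-dimethyl-8-phenyl-1-oxaspiro[2.5]octan-4-ol
Product: 12 (2S,3S)-2-ethenyl-2-(hydroxymethyl)-4,4-dimethyl-3-phenylcyclohexan-1-one (CH2OH cis to phenyl)
Conditions: BF3·OEt2 (0.2 equiv), CH2Cl2, −78 °C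
Reagents that add atoms: none
Why: Lewis‑acid opening of the epoxide at its tertiary carbon triggers a semipinacol rearrangement of the 2,3‑epoxy alcohol (Tsuchihashi–Suzuki type) in which the vinyl group, antiperiplanar to the breaking C–O bond, shifts suprafacially from C1 to C10, so the C1 configuration is relayed to the new quaternary carbon (C9 vinyl trans, C20 hydroxymethyl cis to phenyl) and C1 returns to a ketone.

**Step 7**
Reactants: 12 (2S,3S)-2-ethenyl-2-(hydroxymethyl)-4,4-dimethyl-3-phenylcyclohexan-1-one
Product: 13 (1S,2S,3S)-2-ethenyl-2-(hydroxymethyl)-4,4-dimethyl-3-phenylcyclohexan-1-ol (OH, CH2OH and phenyl all cis)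
Conditions: NaBH4, MeOH, −40 °C
Reagents that add atoms: none
Why: Borohydride reduction from the ketone face opposite the hydroxymethyl and phenyl groups (axial attack in the C20‑axial chair) gives the equatorial C1 alcohol cis to CH2OH, setting C1.

**Step 8**
Reactants: 13 (1S,2S,3S)-2-ethenyl-2-(hydroxymethyl)-4,4-dimethyl-3-phenylcyclohexan-1-ol; 14 diketene
Product: 16 C1 acetate and C20 3-oxobutanoate of diol 13, via mono-acetoacetate 15 (not isolated)
Conditions: DMAP (cat.), THF, −20 °C; then Ac2O, pyridine, rt
Reagents that add atoms: acetic anhydride, CC(=O)OC(C)=O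
Why: Nucleophile‑catalysed ring opening of diketene acylates the primary alcohol faster than the flanked secondary one, and ordinary acetylation then installs the C1 acetate of the target without touching a stereocentre.

**Step 9**
Reactants: 16 C1 acetate and C20 3-oxobutanoate of diol 13
Product: 19 4-acetyl-10,10-dimethyl-3-oxo-11-phenyl-2-oxaspiro[5.5]undec-4-en-7-yl acetate (ring A configuration as in 13), via ozonide 17 (not isolated), via aldehyde 18 (not isolated)
Conditions: O3, CH2Cl2, −78 °C; Me2S; then piperidine (cat.), AcOH (cat.), rt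
Reagents that add atoms: none
Why: Ozonolysis with reductive work‑up turns the vinyl group into the non‑enolisable C9 aldehyde, which closes the six‑membered lactone by intramolecular Knoevenagel condensation with the tethered acetoacetate (as in the 3‑acetylcoumarin synthesis) without creating a stereocentre.

**Step 10**
Reactants: 19 4-acetyl-10,10-dimethyl-3-oxo-11-phenyl-2-oxaspiro[5.5]undec-4-en-7-yl acetate; 20 buta-1,3-diene
Product: 21 Diels–Alder adduct: cyclohexene ring C (C12=C13) cis-fused to the lactone at C8–C9 with acetyl on C8 (H9 and acetyl cis; ring C on the lactone face syn to C1–OAc)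
Conditions: ZnCl2 (30 mol %), CH2Cl2, 0 °C → rt (sealed tube)
Reagents that add atoms: none
Why: Lewis‑acid‑catalysed Diels–Alder reaction of the doubly activated 2‑acyl enoate forms ring C and the C8 quaternary centre in one suprafacial event, the diene approaching C8=C9 anti to the bulkier CH(Ph)–CMe2 arm of the spiro ring, which sets C9 and C8.

**Step 11**
Reactants: 21 Diels–Alder adduct
Product: 22 tetracyclic 15-oxo lactone with C11=C12 alkene, C16H2 and C5 phenyl (bicyclo[3.2.1]oct-2-ene rings C/D complete)
Conditions: Pd(OCOCF3)2 (10 mol %), DMSO (20 mol %), O2 (1 atm), AcOH, 80 °C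
Reagents that add atoms: none
Why: Proposed new method: electrophilic divalent palladium trifluoroacetate palladates the only enolisable position (the acetyl CH3, C16) to a C‑bound palladium enolate that cannot undergo the usual β‑hydride elimination because C8 is quaternary, so it inserts the cyclohexene by 5‑exo syn‑carbopalladation (C16–C13, ring D, possible only on the face carrying the acetyl group, which fixes C13), β‑hydride elimination towards C11 (the other β‑carbon is a bridgehead) releases the alkene and dioxygen reoxidises zerovalent palladium; the closest known reactions are the palladium‑mediated cycloalkenylation of silyl enol ethers (Saegusa/Toyota–Ihara type) and aerobic palladium‑enolate dehydrogenation of ketones.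

**Step 12**
Reactants: 22 tetracyclic 15-oxo lactone with C11=C12 alkene
Product: 23 16-methylidene derivative of 22
Conditions: (CH2O)n, PhNHMe·CF3CO2H, THF, reflux
Reagents that add atoms: formaldehyde (used as paraformaldehyde), C=O
Why: Mannich‑type α‑methylenation of a ketone with formaldehyde and an anilinium salt (Gras procedure) is regiospecific because C16 is the only enolisable carbon, and no stereocentre is formed.

**Step 13**
Reactants: 23 16-methylidene derivative of 22
Product: 24 C5-phenyl analogue of the target (phenyl in place of CO2H; all other stereocentres as in the target)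
Conditions: H2 (1 atm), Pd/C, EtOAc, rt
Reagents that add atoms: none
Why: Heterogeneous hydrogenation adds hydrogen to the exocyclic enone from the convex exo face of the bicyclo[3.2.1]octane (away from the C11–C12 bridge), placing the C16 methyl endo as required, and saturates C11=C12 at the same time.

**Step 14**
Reactants: 24 C5-phenyl analogue of the target
Product: 25 target CNP0161834.1
Conditions: RuCl3 (5 mol %), NaIO4, CCl4/MeCN/H2O, rt
Reagents that add atoms: sodium periodate (oxygen carried by catalytic RuO4), [Na+].[O-]I(=O)(=O)=O; water, O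
Why: Catalytic ruthenium tetroxide oxidation (Sharpless conditions) degrades the phenyl ring to the carboxylic acid while esters, lactone and ketone survive, and C5 keeps its equatorial, thermodynamically preferred configuration.

**Compound list**
1 | isobutyraldehyde (2-methylpropanal) | CC(C)C=O | starting material
2 | methyl vinyl ketone (but-3-en-2-one) | CC(=O)C=C | starting material
3 | 4,4-dimethylcyclohex-2-en-1-one | CC1(C)CCC(=O)C=C1 | intermediate
4 | phenylzinc bromide | Br[Zn]c1ccccc1 | starting material
5 | (S)-trimethyl[(4,4-dimethyl-3-phenylcyclohex-1-en-1-yl)oxy]silane | C[Si](C)(C)OC1=C[C@H](c2ccccc2)C(C)(C)CC1 | intermediate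
6 | (3S)-2-[(dimethylamino)methyl]-4,4-dimethyl-3-phenylcyclohexan-1-one (Mannich base, C2 epimers, not isolated) | O=C1CCC(C)(C)[C@@H](c2ccccc2)C1CN(C)C | intermediate
7 | N-methyl quaternary ammonium iodide of 6 (not isolated) | O=C1CCC(C)(C)[C@@H](c2ccccc2)C1C[N+](C)(C)C.[I-] | intermediate
8 | (S)-4,4-dimethyl-2-methylidene-3-phenylcyclohexan-1-one | O=C1CCC(C)(C)[C@@H](c2ccccc2)C1=C | intermediate
9 | vinylmagnesium bromide | C=C[Mg]Br | starting material
10 | (1R,3S)-1-ethenyl-4,4-dimethyl-2-methylidene-3-phenylcyclohexan-1-ol (vinyl trans to phenyl) | O[C@@]1(C=C)CCC(C)(C)[C@@H](c2ccccc2)C1=C | intermediate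
11 | 4-ethenyl-7,7-dimethyl-8-phenyl-1-oxaspiro[2.5]octan-4-ol (epoxide O cis to OH, vinyl trans to phenyl) | O[C@@]1(C=C)CCC(C)(C)[C@@H](c2ccccc2)[C@]13CO3 | intermediate
12 | (2S,3S)-2-ethenyl-2-(hydroxymethyl)-4,4-dimethyl-3-phenylcyclohexan-1-one | O=C1CCC(C)(C)[C@@H](c2ccccc2)[C@@]1(C=C)CO | intermediate
13 | (1S,2S,3S)-2-ethenyl-2-(hydroxymethyl)-4,4-dimethyl-3-phenylcyclohexan-1-ol | O[C@H]1CCC(C)(C)[C@@H](c2ccccc2)[C@@]1(C=C)CO | intermediate
14 | diketene (4-methylideneoxetan-2-one) | C=C1CC(=O)O1 | starting material
15 | 3-oxobutanoate of the primary alcohol of 13 (not isolated) | O[C@H]1CCC(C)(C)[C@@H](c2ccccc2)[C@@]1(C=C)COC(=O)CC(C)=O | intermediate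
16 | C1 acetate and C20 3-oxobutanoate of 13 | CC(=O)O[C@H]1CCC(C)(C)[C@@H](c2ccccc2)[C@@]1(C=C)COC(=O)CC(C)=O | intermediate
17 | 1,2,4-trioxolane (ozonide) of the vinyl group of 16 (not isolated) | CC(=O)O[C@H]1CCC(C)(C)[C@@H](c2ccccc2)[C@@]1(C2OCOO2)COC(=O)CC(C)=O | intermediate
18 | C9 aldehyde (vinyl of 16 replaced by CHO, not isolated) | CC(=O)O[C@H]1CCC(C)(C)[C@@H](c2ccccc2)[C@@]1(C=O)COC(=O)CC(C)=O | intermediate
19 | 4-acetyl-10,10-dimethyl-3-oxo-11-phenyl-2-oxaspiro[5.5]undec-4-en-7-yl acetate (lactone CH2O cis to OAc and phenyl) | CC(=O)O[C@H]1CCC(C)(C)[C@@H](c3ccccc3)[C@@]12COC(=O)C(C(C)=O)=C2 | intermediate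
20 | buta-1,3-diene | C=CC=C | starting material
21 | Diels–Alder adduct: ring C cyclohexene (C12=C13) cis-fused to the lactone, acetyl on C8 cis to H9 | CC(=O)O[C@H]1CCC(C)(C)[C@@H](c4ccccc4)[C@@]12COC(=O)[C@@]3(C(C)=O)CC=CC[C@@H]23 | intermediate
22 | tetracyclic 15-oxo lactone, C11=C12 alkene, C16H2, C5 phenyl | CC(=O)O[C@H]1CCC(C)(C)[C@@H](c4ccccc4)[C@@]12COC(=O)[C@@]13C[C@@H](C=C[C@H]12)CC3=O | intermediate
23 | 16-methylidene derivative of 22 | CC(=O)O[C@H]1CCC(C)(C)[C@@H](c4ccccc4)[C@@]12COC(=O)[C@@]13C[C@@H](C=C[C@H]12)C(=C)C3=O | intermediate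
24 | C5-phenyl analogue of the target (16-methyl endo) | CC(=O)O[C@H]1CCC(C)(C)[C@@H](c4ccccc4)[C@@]12COC(=O)[C@@]13C[C@@H](CC[C@H]12)[C@@H](C)C3=O | intermediate
25 | CNP0161834.1 | CC(=O)O[C@H]1CCC(C)(C)[C@@H](C(=O)O)[C@@]12COC(=O)[C@@]13C[C@@H](CC[C@H]12)[C@@H](C)C3=O | target

**Step count**
Total steps: 14. Longest linear sequence: 14 (fully linear; 1, 2, 4, 9, 14 and 20 are commercial and none has more than eight non‑hydrogen atoms).

**Three steps most likely to fail**

Step 4 (face selectivity of the Grignard addition, which decides the configuration of C10). Fallback from 8: ethynylmagnesium bromide (THF, −78 °C), a slim nucleophile that attacks anti to phenyl from either chair, gives the ethynyl carbinol F1. Semi‑hydrogenation (H2, Pd/CaCO3 poisoned with Pb(OAc)2, quinoline) then comes back to the route at 10.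

Step 11 (the proposed palladium cyclisation; possible failures are no α‑palladation of the hindered methyl ketone, allylic oxidation of the cyclohexene, or 6‑endo closure). Known‑chemistry fallback from 21: soft enolisation (TBSOTf, Et3N, CH2Cl2, 0 °C) gives the tert‑butyldimethylsilyl enol ether F2. The established palladium‑mediated cycloalkenylation of silyl enol ethers (Pd(OAc)2, DMSO, O2, 45 °C) then closes ring D and comes back at 22.

Step 13 (C16 configuration; hydrogen might be delivered mainly to the other face).

**Further compounds**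
F1 | step 4 | (1R,3S)-1-ethynyl-4,4-dimethyl-2-methylidene-3-phenylcyclohexan-1-ol (ethynyl trans to phenyl) | O[C@@]1(C#C)CCC(C)(C)[C@@H](c2ccccc2)C1=C
F2 | step 11 | tert-butyldimethylsilyl enol ether of the acetyl group of 21 | CC(=O)O[C@H]1CCC(C)(C)[C@@H](c4ccccc4)[C@@]12COC(=O)[C@@]3(C(=C)O[Si](C)(C)C(C)(C)C)CC=CC[C@@H]23
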